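**Two rates.** The constants of coupling and pairing set two losses of dissolved substrate against each other in this flask, one first-order in it and the other second-order. With coupling partner at saturation, coupling runs pseudo-first-order at k_c = 0.0701 s⁻¹. Pairing into side product is second order, so its loss per unit of dissolved substrate grows with the level: at the solubility s = 34 mM that loss is k_d = 0.0313 s⁻¹, slower than k_c. The clock stays out of the contest, since 1/k_c = 14.3 s is far shorter than the run.

solid substrate 0.091 M; gas 9.1 mM (held); time 8.0 min

    solid substrate ⇌ dissolved substrate, rate k1*(cs1 - [dissolved substrate]) while solid is left; crystals form when [dissolved substrate] > cs1 (cs1 = 34 mM, k1 = 0.18 s⁻¹)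
    dissolved substrate + coupling partner → target (k2 = 7.7 M⁻¹ s⁻¹)
    coupling partner → decomposed reagent (k3 = 0.0071 s⁻¹)
    crystals ⇌ target, rate k4*(cs4 - [target]) while solid is left; crystals form when [target] > cs4 (cs4 = 37 mM, k4 = 6.9 s⁻¹)
    gas ⇌ coupling partner, rate k5*(csat - [coupling partner]) (k5 = 0.42 s⁻¹, csat = 9.1 mM)
    2 dissolved substrate → side product (k6 = 0.46 M⁻¹ s⁻¹)

* the target and crystals together standing at 8.0 min, as a percentage of the solid substrate charged
* concentration of dissolved substrate in solution at 2.0 min, in percent of saturation
* the change that raises the amount of target and crystals together at 8.0 min, in percent of the solid substrate charged most ("none" if none brings more than 2 percentage points) (south-east / south / south-west / north-east / none)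
* amount of target and crystals together at 8.0 min, in percent of the solid substrate charged, after south-east

- south-east: doubling the dissolution coefficient of step 4, all else as stated
- south: doubling the saturation concentration of gas, all else as stated
- south-west: doubling the solubility in step 4, all else as stated
- north-east: doubling the transfer coefficient of step 5, all else as stated

- in percentages every species weighs as the solid substrate in it: one side product counts as two
- for target the crystals are counted in
- a step written with two of one species runs at k times the square of its concentration and takes two of it each time
- as a solid, counted per litre of solution: solid substrate, crystals
- at the start none of coupling partner is dissolved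
- at the start none of the solid substrate is in solution
- dissolved substrate means what is dissolved; the solid is not counted in it
- run time (flask): 8.0 min

**Crossover level.** The two losses meet at one level, carried as A* = 76.2 mM, the crossover level: the dissolved substrate at which both losses run equally with coupling partner at saturation. At level A, the ratio of the two losses (the selectivity factor) is A*/A, so the share going to target is A*/(A*+A).

**Own reckoning.** The charge C above s passes at level s, with share 0.691. The last s then falls away, and integrating the share gives A*·ln((A*+s)/A*) = 28.1 mM. Together these give y = 74.2%. Both levels are ceilings, and they pull opposite ways on the share. A* holds neither constant of the target's dissolution, so I expect yb to equal y. Doubling the gas saturation doubles A*, so I choose south.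

**Forecast.** It gives 73%, 0.39%, south and 73%, arguing: “Crystals count with target and target does not react further”.

**Result.** The flask gives 73.0%, 0.389%, south (gain 14 percentage points; north-east 3.7 points) and 73.0%. Side product holds 27.0%.

**Neighbour flask.** The flask charged with 0.036 M stands 2.00 mM above s, so the same A* gives 81.9%. That flask gives 80.3%, with 19.7% as side product and 0% as crystals.

The rate constants were set for the occasion; what happens was integrated by code.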